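The numbers are made up; the result is computed.

The racemization catalyst turns the left-handed substrate into the right-handed one and back, while a single-handed coupling partner takes both hands away into their products.

    coupling partner + right-handed substrate → right-handed product (k1 = 1.4 /M/s, Ea1 = 54.0 kJ/mol)
    coupling partner + left-handed substrate → left-handed product (k2 = 3.5 /M/s, Ea2 = 39.0 kJ/mol)
    left-handed substrate + racemization catalyst ⇌ right-handed substrate + racemization catalyst, rate k3*[racemization catalyst]*[left-handed substrate] forward; the back reaction follows from the equilibrium constant (k3 = 130 /M/s, Ea3 = 40.0 kJ/mol)
    2 racemization catalyst ⇌ resting dimer, settled at all times (K4 = 9600 /M, ΔH4 = −7.00 kJ/mol)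
    (constants at 25 °C)

| flask | left-handed substrate | coupling partner | racemization catalyst | right-handed substrate | temperature | time |
|---|---|---|---|---|---|---|
| larch | 0.10 M | 3.00 equiv | 0.1 mol% | 0.10 M | 5 °C | 2.5 min |
| alder | 0.10 M | 3.00 equiv | 0.1 mol% | 0.10 M | 25 °C | 2.5 min |
| maple | 0.10 M | 3.00 equiv | 0.1 mol% | 0.10 M | −15 °C | 2.5 min |

- coupling partner is single-handed; left-handed substrate and right-handed substrate are mirror images of each other, charged as a racemate, each of them at the stated concentration
- a doubled species enters its step squared and goes two at a time
- the constants hold at 25 °C; other temperatures follow from the activation energies and enthalpies
- the handed part of coupling partner does not stay in what it makes, so the products of the two hands are mirror images too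

- which flask leads in amount of left-handed product, in percent of the left-handed substrate and right-handed substrate together charged ("all alike" within 1.5 percentage points) (larch / alder / maple / all alike)
- how much left-handed product is there at the end, in percent of the left-handed substrate and right-handed substrate together charged: larch
- how much left-handed product is there at the end, in percent of the left-handed substrate and right-handed substrate together charged: alder
- how much left-handed product is there at the end, in percent of the left-handed substrate and right-handed substrate together charged: maple

Two numbers seem at odds. In maple the left-handed substrate starts out coupling 6.4 times as fast as the right-handed one (the selectivity factor), yet each hand is 50.0% of the charge, and the coupling partner, at 0.300 M, is more than both hands need. So the fast hand merely goes first, and the left-handed product can pass that figure by flips, molecules that change hand before they couple.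

I follow one molecule. Out of 1.00 × 10⁻⁴ M charged, the balance with the resting dimer leaves c(racemization catalyst) at 5.07 × 10⁻⁵ M in alder, so a molecule there flips at 0.00659 /s. Against this it couples at its rate constant times c(coupling partner). Taking the left hand to go first, c(coupling partner) falls from 0.300 M to 0.200 M while left-handed substrate couples, then to 0.100 M while right-handed substrate couples. The logarithmic means, which a chance averaged over molecules requires, are 0.247 M and 0.144 M.

In alder a right-handed molecule therefore flips with chance 3.26% and a left-handed one with chance 0.763%. The difference, 2.50%, is the net flip chance, my estimate of the part of the right-handed charge that ends as left-handed product. This puts alder at 51.2%.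

For maple, against alder, step 1 slows by a factor of 29 and step 3 by a factor of 12, and the dimer constant becomes 14900 /M, leaving 4.36 × 10⁻⁵ M free. So 4.65 × 10⁻⁴ /s gives a net flip chance of 6.11%, or 53.1% for a finished run. But the clock of step 1 at the closing c(coupling partner) I took, 0.100 M, is in maple 3.48 min, longer than the run, while in alder it is 7.14 s, far shorter than the run. I commit to the alder figure, and for maple to somewhere under its finished-run figure.

The forecast says all alike, with 50.8% for larch, 50.4% for alder, where I differ, and 51.4% for maple, since “the dimer-limited racemization is far slower than coupling”.

The simulation gives all alike: larch 51.6%, alder 51.0%, maple 51.3%. The forecast is right on each within the tolerance.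

In alder the net flip chance of 2.50% gave 51.2% against 51.0%. In maple, left for 25.0 min, the net flip chance of 6.11%, 2.44 times that of alder, gives 53.1% against 52.7%, the run of 2.5 min having reached a conversion of 85.3%. The right-handed coupling is the main reason the left-handed product stays near its charged share: struck out of alder, the left-handed product rises from 51.0% to 80.8%, which is 61% of what is missing from the whole charge.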